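All constants are those of an exercise.

I start from a one-step world and add to it what this flask has, one process at a time.

    partner + intermediate → product (k1 = 4060 M⁻¹ s⁻¹)
    substrate → intermediate (k2 = 0.134 s⁻¹)

substrate 5.0 × 10⁻⁴ M; partner 0.500 mM; time 8.0 s

1. at 8.0 s, what has stopped the reaction, if anything has (all of the substrate has reacted / it is still moving / the partner has run out first)
2. amount of product at 8.0 s, in percent of the substrate charged
3. amount of intermediate at 8.0 s, in percent of the substrate charged

- the reaction counts as stopped when no species that holds the substrate changes by six tenths of a point or more over the second half of the time
- run time (flask): 8.0 s

1. Call k the constant of substrate → intermediate (0.134 s⁻¹) and K that of partner + intermediate (4060 M⁻¹ s⁻¹). Substrate has one arrow out, so the fraction left at time t is s = exp(−kt), here 34.2%. In the one-step world the rest is product, 65.8%.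

2. Now I add the second step, with partner held at its charge. Intermediate's half-life there, 0.34 s, is short against 8.0 s, so I let making balance using (the steady-state approximation). That gives the holding ratio h = k/(K × charged partner), intermediate per substrate at full partner, 0.0660. Intermediate is s·h = 2.26%, and product 63.5%.

3. Now partner falls. It goes one for one with product and the charges are equal, so its fraction left is f = 1 − product, 36.5%, and the ratio becomes h/f. Intermediate rises to 6.19%, and product drops to 59.6%.

4. I go round once more: f = 40.4%, intermediate 5.59%, product 60.2%. I commit to these. Substrate moves 24 percentage points over the second half, so the flask is still moving.

The forecast answers "it is still moving", with 60% product and 5.8% intermediate, on the ground that “The intermediate is consumed much faster than it forms”.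

The flask's answer is "it is still moving", with 60.0% product and 5.75% intermediate. At 8.00 s intermediate is made at 0.983 of the rate at which it is used up. The holding ratio also reads the flask at 4.00 s: with partner at 64.5% of its own charge and substrate at 58.5% of the substrate charged, h/f × s gives 5.99%, and the flask holds 6.03%.

In the neighbour flask with 0.0013 M of partner, h is 0.0254 and f about 74.7%, so I expect 1.16% intermediate and 64.6% product. That flask gives 1.19% and 64.6%.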